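## The problem

The target, 6-hydroxy-8-(2-hydroxy-4-methoxy-6-pentylphenoxy)-3-pentyl-1H-isochromen-1-one (22), is an achiral diaryl ether. It is a 3-pentylisocoumarin (benzo ring A fused at C4a–C8a to the enol-lactone ring C) whose C8 oxygen carries a second arene, ring B. With no stereocentre to set, the task is one of regiochemistry and of telling oxygens apart.

The bridging oxygen is the hard bond. On ring B it lies between the 2'-hydroxyl and the 6'-pentyl group, on ring A it lies peri to the C1 carbonyl, and both rings are electron-rich. A late copper- or palladium-mediated union of two finished arenes would therefore be doubly ortho-hindered and electronically unfavourable.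

Four ring oxygens must end in three different states: 6-OH and 2'-OH free, 4'-OMe, and 8-O as the bridge. No selective demethylation can be used, because a methyl ether has to survive on ring B.

Ring C opens with hydroxide or alkoxide and can be over-reduced at C3=C4. Unprotected ring B has a para-related oxygen pair and oxidises readily, so the end game must be mild and non-oxidative.

The enabling feature is ring A itself: a benzene fused to the 6-pentyl-2-pyranone ring C, with oxygen at C6 and C8 on either side of the unsubstituted C7. C7, C8, C8a and C4a can be taken from the four diene carbons of a second 2-pyranone fused to ring C, and C5–C6 from a ketene acetal, the lactone bridge of that second pyranone leaving as carbon dioxide. In such a pyrano[4,3-b]pyran-2,5-dione the carbon that becomes C8 is the β-carbon of a vinylogous acid. The hindered ring-B phenol can be attached there by addition–elimination before ring A exists as an arene.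

## Retrosynthesis

**22 ⇒ 20 (through 21).** No skeletal bond is cut; only the 6-O–Si and 2'-O–benzyl bonds are broken. Benzyl is chosen for the 2'-oxygen because it survives peracid, strong base, a vinylogous acid chloride and 110 °C, and falls under neutral hydrogenolysis. The silyl group on the 6-oxygen is simply what the ring-forming step leaves behind. The forward reaction must cleave both groups without reducing C3=C4 of ring C.

**20 ⇒ 15 + 17.** Ring A is cut at C4a–C5 and C6–C7, and a C(=O)–O bridge is put back between C7 and C4a. The neighbouring cut, the C8–O ether bond of a finished isocoumarin, would call for coupling two hindered electron-rich arenes. A cut at C1–C8a or C3–C4 would leave ring A with its three differentiated substituents still to be assembled. The cut chosen removes a whole benzene ring and leaves the bis-lactone 15 and the two-carbon ketene acetal 17. The forward cycloaddition must engage the aryloxy-bearing pyranone of 15 and not ring C, must place the CH2 of 17 on the ring-fusion carbon, and must then shed the lactone bridge and one silyloxy group to aromatise.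

**17 ⇒ 16.** One O–Si bond is cut; the forward step is O-silylation of the lithium enolate of the silyl ester 16.

**15 ⇒ 14 + 8.** The C4–O bond of 15 (the future C8–O) is cut. At this stage the carbon is the β-position of a vinylogous acid chloride, so the ether can be made by metal-free addition–elimination. This separates ring B, as phenol 8, from the bicyclic core 14. The forward step asks the phenoxide of 8 to attack C4 of 14 rather than a lactone carbonyl.

**14 ⇒ 13 ⇒ 11 + 12.** The C–Cl bond goes back to the enolic C–OH of 13. Then the C4–C4a and O1–C2 bonds of the second pyranone are cut, which returns the monocyclic 4-hydroxypyranone 11 and the three-carbon bis-electrophile 12. The forward annulation must acylate C3 of 11 and lactonise onto its 4-oxygen.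

**11 ⇒ 9 + 10.** The bond between the first and second carbons of the pentyl chain is cut. This leads to the commercial methylpyranone 9 and the butyl halide 10 in one step, where acylating an acetoacetate dianion and cyclising would take two. The forward step needs alkylation at the methyl group of the dianion of 9 and not at C3 or oxygen.

**8 ⇒ 7 ⇒ 5 + 6.** The side-chain alkene of 7 is saturated in the forward sense, and its C=C bond is cut to the salicylaldehyde 5 and the four-carbon phosphonium salt 6. The forward reduction must spare the benzyl ether.

**5 ⇒ 4 ⇒ 2 ⇒ 1.** The formyl carbon of 5 is removed from the only free ortho position of phenol 4. The hydroxyl of 4 goes back to the formyl group of 2 (aryl migration to oxygen), and the benzyl ether of 2 to the hydroxyl of 1. In this order the benzyl group is placed on the only hydroxyl of 1 before the second oxygen exists, so the two catechol oxygens are never both free and never have to be distinguished. The new hydroxyl arises para to the methoxy group, as the bridging oxygen must be.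

## Roads not taken

**Alternative 1:** Ring B is cut at C2'–C3' and C4'–C5' and grown on the ether oxygen. The precursors are the racemic cyclobutenone A2, whose sp3 carbon carries the complete ring A–C unit as an aryloxy group, and methoxyacetylene A3.
- Forward key step: heating opens A2 to a vinylketene, which adds A3 in a [2+2] sense. A four-electron ring opening and a six-electron electrocyclisation then give the phenol A1.
- Merits: the three ring-B oxygens are born differentiated (2'-OH free, 4'-OMe from A3, 1'-O already the bridge). No ring-B protecting group and no separate ring-B synthesis are needed. In this respect it is better than the chosen plan, which spends five steps on phenol 8 and carries a benzyl ether to the end.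
- Weak points: A2 is a substrate type without close precedent. Its assembly from an aryloxyketene and an unactivated terminal alkyne is uncertain, and the isocoumarin phenol it is built on needs its own full synthesis first, so the route is linear. A3 is volatile and unstable and must be made and used in excess. The phenol A1 is formed in the presence of ketenes, which can acylate it.
- Comparison: the chosen plan sets against this elegance two cheap and fully precedented building blocks (8 and 13) and a key step that forms ring A on an existing, stable bis-lactone.

**Alternative 2:** Ring A is cut at C8–C8a and C4a–C5. The precursors are the 1-aryloxy-3-silyloxycyclohexadiene A5 and the diynoate A6.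
- Forward key step: [4+2] addition across the ester-bearing triple bond of A6, then cycloreversion with loss of the CH2–CH2 bridge, gives the benzoate A4. Lactonisation onto the alkyne, desilylation and hydrogenolysis must follow.
- Merits: both donor oxygens of A5 polarise the diene toward the β-carbon of the ynoate, so the regiochemistry is matched. This benzannulation type has the broader precedent, and the tert-butyldimethylsilyl ether of A4 is robust enough to purify. In both respects it is stronger than the chosen key step.
- Weak points: the bond C8–C8a must form at a fully substituted diene terminus bearing the doubly ortho-substituted ring B. Extrusion of the bridge needs high temperature, at which a conjugated diyne can also react at its distal alkyne or oligomerise. Ring C still has to be closed afterwards, with 6-endo against 5-exo selectivity to control, so three operations follow the key step instead of one. A5 needs the same phenol 8 and the same kind of addition–elimination, so nothing is saved on ring B.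
- Comparison: the chosen plan offers ring C already in place, a shorter end game and no late alkyne chemistry.

**Alternative 3:** Ring B is cut at C1'–C6'. The precursor is the 4-pyranone A8, whose side-chain CH2 is attached to the ring-A oxygen.
- Forward key step: aqueous hydroxide opens A8 to the triketone A9. The aryloxy-bearing methylene of A9 condenses with the pentyl ketone, the ring aromatises to the resorcinol A7, and acid recloses ring C, which is expected to open under the same conditions.
- Merits: the hindered bridging oxygen is attached by simple O-alkylation with a primary halide, the easiest ether formation of all four plans and easier than the addition–elimination of the chosen route. No ring-B building block has to be made.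
- Weak points: A9 can close in two directions (the methylene next to the butyl chain can attack the carbonyl next to the aryloxymethyl group) or revert to the pyranone, and only a modest acidity difference decides. The whole molecule is exposed to hot hydroxide. A7 then needs 4'-O-methylation selective over the 2'-hydroxyl, followed by debenzylation.
- Comparison: the chosen plan accepts a harder ether-forming step, but every oxygen arrives differentiated and no regiochemical choice is left to an aldol condensation.

Key step: step 11

Remark on the chemistry: the target has no stereocentre. Alkene 7 is expected as a Z-rich E/Z mixture (drawn Z), and cycloadduct 18 as a racemate (one enantiomer drawn); neither affects the outcome.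

## Route

Step 1
Reactants: 1 2-hydroxy-4-methoxybenzaldehyde
Product: 2 2-(benzyloxy)-4-methoxybenzaldehyde
Conditions: BnBr (1.2 equiv), K2CO3, DMF, 50 °C
Reagents that add atoms: benzyl bromide, BrCc1ccccc1
Why: Williamson etherification of the only hydroxyl; the aldehyde is inert to carbonate, and the benzyl ether survives every later step until the final hydrogenolysis.

Step 2
Reactants: 2 2-(benzyloxy)-4-methoxybenzaldehyde
Product: 4 2-(benzyloxy)-4-methoxyphenol, via 2-(benzyloxy)-4-methoxyphenyl formate 3 (not isolated)
Conditions: mCPBA, CH2Cl2, 0 °C → rt; aq. NaHCO3 wash; K2CO3 (cat.), MeOH, rt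
Reagents that add atoms: 3-chloroperoxybenzoic acid (mCPBA), O=C(OO)c1cccc(Cl)c1
Why: Baeyer–Villiger (Dakin-type) oxidation: the aryl group, activated by ortho and para alkoxy groups, migrates in preference to hydride, and mild methanolysis of formate 3 frees a hydroxyl para to the methoxy group, the future bridging oxygen.

Step 3
Reactants: 4 2-(benzyloxy)-4-methoxyphenol
Product: 5 3-(benzyloxy)-2-hydroxy-5-methoxybenzaldehyde
Conditions: MgCl2 (2 equiv), Et3N (4 equiv), (CH2O)n (6 equiv), MeCN, reflux; 1 M HCl work-up
Reagents that add atoms: paraformaldehyde (as formaldehyde), C=O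
Why: Magnesium-mediated ortho-formylation (Casnati–Skattebøl conditions): the magnesium phenoxide delivers formaldehyde only ortho to oxygen, only one ortho position is free, and a second formaldehyde equivalent acts as hydride acceptor.

Step 4
Reactants: 5 3-(benzyloxy)-2-hydroxy-5-methoxybenzaldehyde; 6 butyltriphenylphosphonium bromide
Product: 7 2-(benzyloxy)-4-methoxy-6-[(1Z)-pent-1-en-1-yl]phenol
Conditions: 6 (2.3 equiv), KN(SiMe3)2 (2.2 equiv), THF, 0 °C; then 5, 0 °C → rt
Reagents that add atoms: none
Why: Wittig olefination with a non-stabilised ylide: one equivalent of ylide is spent on the phenol, the phenoxide aldehyde still reacts, and the alkene geometry is irrelevant because step 5 saturates it.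

Step 5
Reactants: 7 2-(benzyloxy)-4-methoxy-6-[(1Z)-pent-1-en-1-yl]phenol
Product: 8 2-(benzyloxy)-4-methoxy-6-pentylphenol
Conditions: H2 (1 atm), RhCl(PPh3)3 (5 mol%), toluene–EtOH (1:1), rt
Reagents that add atoms: none
Why: Homogeneous hydrogenation with RhCl(PPh3)3 saturates the disubstituted alkene and does not hydrogenolyse the aryl benzyl ether, which a heterogeneous palladium catalyst would endanger.

Step 6
Reactants: 9 4-hydroxy-6-methyl-2H-pyran-2-one; 10 1-iodobutane
Product: 11 4-hydroxy-6-pentyl-2H-pyran-2-one
Conditions: LiN(iPr)2 (2.3 equiv, commercial solution), THF–DMPU, −78 °C; then 10, −78 °C → rt; aq. HCl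
Reagents that add atoms: none
Why: Dianion alkylation: the second deprotonation occurs at the 6-methyl group (vinylogous to the lactone carbonyl), and this more basic carbanion site is alkylated by the primary iodide, as is known for 9.

Step 7
Reactants: 11 4-hydroxy-6-pentyl-2H-pyran-2-one; 12 malonyl dichloride
Product: 13 4-hydroxy-7-pentyl-2H,5H-pyrano[4,3-b]pyran-2,5-dione
Conditions: 12 (1.3 equiv), CF3CO2H, 70 °C
Reagents that add atoms: none
Why: Known annulation of 4-hydroxy-2-pyranones: one acyl chloride acylates the nucleophilic C3, the other lactonises onto the 4-oxygen, and the new ring enolises to a second 4-hydroxy-2-pyranone.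

Step 8
Reactants: 13 4-hydroxy-7-pentyl-2H,5H-pyrano[4,3-b]pyran-2,5-dione
Product: 14 4-chloro-7-pentyl-2H,5H-pyrano[4,3-b]pyran-2,5-dione
Conditions: POCl3 (solvent), Et3N (1.1 equiv), 60 °C; ice-water quench
Reagents that add atoms: phosphoryl chloride, O=P(Cl)(Cl)Cl
Why: Deoxychlorination of a vinylogous acid, as practised on 4-hydroxycoumarins and 4-hydroxy-2-pyranones; the enol oxygen is phosphorylated and displaced by chloride while the lactone carbonyls stay intact.

Step 9
Reactants: 14 4-chloro-7-pentyl-2H,5H-pyrano[4,3-b]pyran-2,5-dione; 8 2-(benzyloxy)-4-methoxy-6-pentylphenol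
Product: 15 4-[2-(benzyloxy)-4-methoxy-6-pentylphenoxy]-7-pentyl-2H,5H-pyrano[4,3-b]pyran-2,5-dione
Conditions: K2CO3 (1.5 equiv), MeCN, 0 °C → rt
Reagents that add atoms: none
Why: Addition–elimination of a phenoxide at the β-carbon of a vinylogous acid chloride; C4 is the only carbon with a leaving group, so the hindered ether oxygen is placed irreversibly and without metal catalysis.

Step 10
Reactants: 16 trimethylsilyl acetate
Product: 17 1,1-bis(trimethylsilyloxy)ethene
Conditions: LiN(iPr)2 (1.05 equiv, commercial solution), THF, −78 °C; Me3SiCl, −78 °C → rt; distillation
Reagents that add atoms: chlorotrimethylsilane, C[Si](C)(C)Cl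
Why: Standard preparation of a ketene bis(silyl) acetal: the lithium enolate of the silyl ester is trapped on oxygen by the hard silyl chloride.

Step 11
Reactants: 15 4-[2-(benzyloxy)-4-methoxy-6-pentylphenoxy]-7-pentyl-2H,5H-pyrano[4,3-b]pyran-2,5-dione; 17 1,1-bis(trimethylsilyloxy)ethene
Product: 20 8-[2-(benzyloxy)-4-methoxy-6-pentylphenoxy]-3-pentyl-6-(trimethylsilyloxy)-1H-isochromen-1-one, via bridged lactone cycloadduct 18 (not isolated), via 5,6-dihydroisocoumarin bis(silyl) acetal 19 (not isolated)
Conditions: 17 (4 equiv), toluene, 110 °C, sealed tube, argon; then evaporation of volatiles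
Reagents that add atoms: none
Why: An inverse-electron-demand Diels–Alder reaction between the electron-poor 2-pyranone diene C3=C4–C4a=C8a of 15 and the electron-rich alkene 17: the nucleophilic CH2 of 17 bonds to C8a, which is the β-carbon of the ring C lactone and the δ-carbon of the C2 lactone, and the acetal carbon bonds to the unsubstituted C3–H, either concertedly but asynchronously or through a zwitterion (dienolate plus bis(silyloxy)carbenium ion) that collapses to the same adduct 18. Ring A is therefore closed by an intermolecular [4+2] cycloaddition that forms C4a–C5 and C6–C7 (isocoumarin numbering), not by cyclisation of a tethered chain, and it first appears as the cyclohexene of a 2-oxabicyclo[2.2.2]oct-5-en-3-one. Retro-[4+2] loss of CO2 from 18 gives diene 19, and 1,2-elimination of trimethylsilanol across C5–C6, driven by aromatisation, gives the aryl silyl ether 20 with ring C and the aryl ether untouched. The closest known reaction type is the cycloaddition of 5-acyl and 3-acyl 2-pyranones (coumalate-type esters) with ketene acetals followed by loss of CO2 and alcohol, which gives benzoates oxygenated para or ortho to the acyl group; 15 is a 5-acyl-2-pyranone whose acyl group is tied back as the ring C lactone, a case not yet examined in this reaction. No stereocentre survives: the two bridgehead centres of 18 are fixed relative to each other by the bicycle and are erased on aromatisation. Three selectivities are needed: the diene of the aryloxy-bearing pyranone must react rather than that of ring C, which is secured because the ring C diene ends in two fully substituted carbons (C4a and the pentyl-bearing C7) whereas the chosen diene ends in C3–H; the regiochemistry CH2 to C8a is secured by the two carbonyl groups that make C8a the most electrophilic carbon; and attack at C4 with loss of aryloxide is disfavoured because the aryloxy oxygen donates into C4. Excess 17 silylates the liberated silanol and keeps the medium neutral.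

Step 12
Reactants: 20 8-[2-(benzyloxy)-4-methoxy-6-pentylphenoxy]-3-pentyl-6-(trimethylsilyloxy)-1H-isochromen-1-one
Product: 22 6-hydroxy-8-(2-hydroxy-4-methoxy-6-pentylphenoxy)-3-pentyl-1H-isochromen-1-one, via 6-hydroxy benzyl ether 21 (not isolated)
Conditions: AcOH (cat.), MeOH–EtOAc, rt; then H2 (1 atm), Pd/C, rt
Reagents that add atoms: none
Why: Aryl trimethylsilyl ethers undergo acid-catalysed methanolysis at room temperature, and hydrogenolysis of the aryl benzyl ether over Pd/C is far faster than reduction of the trisubstituted enol-lactone double bond; the methyl ether, the diaryl ether and the lactone are inert.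

## Compound list

1 | 2-hydroxy-4-methoxybenzaldehyde | COc1ccc(C=O)c(O)c1 | starting material
2 | 2-(benzyloxy)-4-methoxybenzaldehyde | COc1ccc(C=O)c(OCc2ccccc2)c1 | intermediate
3 | 2-(benzyloxy)-4-methoxyphenyl formate (not isolated) | COc1ccc(OC=O)c(OCc2ccccc2)c1 | intermediate
4 | 2-(benzyloxy)-4-methoxyphenol | COc1ccc(O)c(OCc2ccccc2)c1 | intermediate
5 | 3-(benzyloxy)-2-hydroxy-5-methoxybenzaldehyde | COc1cc(C=O)c(O)c(OCc2ccccc2)c1 | intermediate
6 | butyltriphenylphosphonium bromide | CCCC[P+](c1ccccc1)(c1ccccc1)c1ccccc1.[Br-] | starting material
7 | 2-(benzyloxy)-4-methoxy-6-[(1Z)-pent-1-en-1-yl]phenol (Z-rich mixture, Z drawn) | CCC/C=C\c1cc(OC)cc(OCc2ccccc2)c1O | intermediate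
8 | 2-(benzyloxy)-4-methoxy-6-pentylphenol | CCCCCc1cc(OC)cc(OCc2ccccc2)c1O | intermediate
9 | 4-hydroxy-6-methyl-2H-pyran-2-one | Cc1cc(O)cc(=O)o1 | starting material
10 | 1-iodobutane | CCCCI | starting material
11 | 4-hydroxy-6-pentyl-2H-pyran-2-one | CCCCCc1cc(O)cc(=O)o1 | intermediate
12 | malonyl dichloride | O=C(Cl)CC(=O)Cl | starting material
13 | 4-hydroxy-7-pentyl-2H,5H-pyrano[4,3-b]pyran-2,5-dione | CCCCCc1cc2oc(=O)cc(O)c2c(=O)o1 | intermediate
14 | 4-chloro-7-pentyl-2H,5H-pyrano[4,3-b]pyran-2,5-dione | CCCCCc1cc2oc(=O)cc(Cl)c2c(=O)o1 | intermediate
15 | 4-[2-(benzyloxy)-4-methoxy-6-pentylphenoxy]-7-pentyl-2H,5H-pyrano[4,3-b]pyran-2,5-dione | CCCCCc1cc2oc(=O)cc(Oc3c(OCc4ccccc4)cc(OC)cc3CCCCC)c2c(=O)o1 | intermediate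
16 | trimethylsilyl acetate | CC(=O)O[Si](C)(C)C | starting material
17 | 1,1-bis(trimethylsilyloxy)ethene | C=C(O[Si](C)(C)C)O[Si](C)(C)C | intermediate
18 | racemic cycloadduct of 15 and 17: 2-oxabicyclo[2.2.2]oct-5-en-3-one fused to ring C, with the CH2 of 17 on the former C8a and the C(OSiMe3)2 on the former C3 of 15 (not isolated, one enantiomer drawn) | CCCCCC1=C[C@@]23CC(O[Si](C)(C)C)(O[Si](C)(C)C)[C@@H](C(=O)O2)C(Oc4c(OCc5ccccc5)cc(OC)cc4CCCCC)=C3C(=O)O1 | intermediate
19 | 8-[2-(benzyloxy)-4-methoxy-6-pentylphenoxy]-3-pentyl-6,6-bis(trimethylsilyloxy)-5,6-dihydro-1H-isochromen-1-one (not isolated) | CCCCCC1=CC2=C(C(=O)O1)C(Oc3c(OCc4ccccc4)cc(OC)cc3CCCCC)=CC(O[Si](C)(C)C)(O[Si](C)(C)C)C2 | intermediate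
20 | 8-[2-(benzyloxy)-4-methoxy-6-pentylphenoxy]-3-pentyl-6-(trimethylsilyloxy)-1H-isochromen-1-one | CCCCCc1cc2cc(O[Si](C)(C)C)cc(Oc3c(OCc4ccccc4)cc(OC)cc3CCCCC)c2c(=O)o1 | intermediate
21 | 8-[2-(benzyloxy)-4-methoxy-6-pentylphenoxy]-6-hydroxy-3-pentyl-1H-isochromen-1-one (not isolated) | CCCCCc1cc2cc(O)cc(Oc3c(OCc4ccccc4)cc(OC)cc3CCCCC)c2c(=O)o1 | intermediate
22 | 6-hydroxy-8-(2-hydroxy-4-methoxy-6-pentylphenoxy)-3-pentyl-1H-isochromen-1-one | CCCCCc1cc2cc(O)cc(Oc3c(O)cc(OC)cc3CCCCC)c2c(=O)o1 | target

## Step count and risks

Total step count: 12. Longest linear sequence: 8 steps (steps 1, 2, 3, 4, 5, 9, 11, 12, from 1 to 22). The pyranone branch (steps 6, 7, 8) and the ketene acetal (step 10) are convergent.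

Least certain steps:

**Key step (step 11).**
- What may go wrong: silyl transfer within the zwitterion can abort ring closure, giving conjugate addition and opening of the aryloxy-bearing pyranone. The acetal may instead add at C4 with expulsion of the aryloxide, or cycloaddition may occur on the ring C diene. Each would consume 15 without forming ring A.
- Fallback: it sets out from 15 and returns at 22. The silyl ketene acetal is replaced by a dialkyl ketene acetal, which cannot transfer silicon and belongs exactly to the precedented reagent class. Commercial bromoacetaldehyde diethyl acetal is exchanged with benzyl alcohol under acid catalysis to bromoacetaldehyde dibenzyl acetal F1. Dehydrobromination with KOC(CH3)3 gives 1,1-bis(benzyloxy)ethene F2. Heating 15 with F2 in toluene should give, after loss of carbon dioxide and benzyl alcohol, 6-(benzyloxy)-8-[2-(benzyloxy)-4-methoxy-6-pentylphenoxy]-3-pentyl-1H-isochromen-1-one F3. Hydrogenolysis of both benzyl ethers of F3 over Pd/C delivers 22.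

**Ether formation (step 9).**
- What may go wrong: the phenoxide of 8, flanked by two ortho substituents, may add slowly at C4. Phenoxide or carbonate can meanwhile attack the lactone carbonyls or the ring-fusion carbon, so the bis-lactone opens before substitution is complete.
- Fallback: it sets out from 8 and returns at 15. The base-mediated displacement is replaced by a silicon-mediated coupling under carbonate-free conditions. Phenol 8 is silylated with hexamethyldisilazane to [2-(benzyloxy)-4-methoxy-6-pentylphenoxy]trimethylsilane F4. F4 is combined with 14 and CsF in MeCN, so that the phenoxide is released only gradually and the strong Si–F bond drives the substitution, giving 15.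

**Chlorination (step 8).**
- What may go wrong: hot POCl3 may degrade the acid-sensitive bis-lactone, or chlorination may be incomplete, and the vinylogous acid chloride may hydrolyse back during the aqueous quench.
- Fallback: it sets out from 13 and returns at 15. The enol is sulfonylated instead of chlorinated: 4-toluenesulfonyl chloride and Et3N in CH2Cl2 at 0 °C give 2,5-dioxo-7-pentyl-2H,5H-pyrano[4,3-b]pyran-4-yl 4-methylbenzenesulfonate F5. F5 is displaced by 8 with K2CO3 in MeCN to give 15.

**Deprotection (step 12).**
- What may go wrong: over-reduction of the C3=C4 enol-lactone double bond during hydrogenolysis, or sluggish cleavage of the hindered benzyl ether that invites such over-reduction on prolonged exposure.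
- Fallback: it sets out from 21, isolated after the methanolysis stage, and returns at 22. Hydrogenolysis is replaced by Lewis-acid dealkylation with BCl3 and pentamethylbenzene as cation scavenger in CH2Cl2 at −78 °C. This removes an aryl benzyl ether without touching an aryl methyl ether or an alkene; no new intermediate is made.

## Further compounds

F1 | step 11 | 2-bromo-1,1-bis(benzyloxy)ethane (bromoacetaldehyde dibenzyl acetal) | BrCC(OCc1ccccc1)OCc1ccccc1
F2 | step 11 | 1,1-bis(benzyloxy)ethene | C=C(OCc1ccccc1)OCc1ccccc1
F3 | step 11 | 6-(benzyloxy)-8-[2-(benzyloxy)-4-methoxy-6-pentylphenoxy]-3-pentyl-1H-isochromen-1-one | CCCCCc1cc2cc(OCc3ccccc3)cc(Oc3c(OCc4ccccc4)cc(OC)cc3CCCCC)c2c(=O)o1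
F4 | step 9 | [2-(benzyloxy)-4-methoxy-6-pentylphenoxy]trimethylsilane | CCCCCc1cc(OC)cc(OCc2ccccc2)c1O[Si](C)(C)C
F5 | step 8 | 2,5-dioxo-7-pentyl-2H,5H-pyrano[4,3-b]pyran-4-yl 4-methylbenzenesulfonate | CCCCCc1cc2oc(=O)cc(OS(=O)(=O)c3ccc(C)cc3)c2c(=O)o1
F0 | step 12 | none | none
A1 | alternative 1 | 6-(benzyloxy)-8-(2-hydroxy-4-methoxy-6-pentylphenoxy)-3-pentyl-1H-isochromen-1-one | CCCCCc1cc2cc(OCc3ccccc3)cc(Oc3c(O)cc(OC)cc3CCCCC)c2c(=O)o1
A2 | alternative 1 | 4-{[6-(benzyloxy)-1-oxo-3-pentyl-1H-isochromen-8-yl]oxy}-3-pentylcyclobut-2-en-1-one (racemic) | CCCCCC1=CC(=O)C1Oc1cc(OCc2ccccc2)cc2cc(CCCCC)oc(=O)c12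
A3 | alternative 1 | methoxyacetylene (methoxyethyne) | COC#C
A4 | alternative 2 | methyl 2-[2-(benzyloxy)-4-methoxy-6-pentylphenoxy]-4-(tert-butyldimethylsilyloxy)-6-(hept-1-yn-1-yl)benzoate | CCCCCC#Cc1cc(O[Si](C)(C)C(C)(C)C)cc(Oc2c(OCc3ccccc3)cc(OC)cc2CCCCC)c1C(=O)OC
A5 | alternative 2 | 1-[2-(benzyloxy)-4-methoxy-6-pentylphenoxy]-3-(tert-butyldimethylsilyloxy)cyclohexa-1,3-diene | CC(C)(C)[Si](C)(C)OC1=CCCC(Oc2c(OCc3ccccc3)cc(OC)cc2CCCCC)=C1
A6 | alternative 2 | methyl deca-2,4-diynoate | CCCCCC#CC#CC(=O)OC
A7 | alternative 3 | 6-(benzyloxy)-8-(2,4-dihydroxy-6-pentylphenoxy)-3-pentyl-1H-isochromen-1-one | CCCCCc1cc2cc(OCc3ccccc3)cc(Oc3c(O)cc(O)cc3CCCCC)c2c(=O)o1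
A8 | alternative 3 | 2-({[6-(benzyloxy)-1-oxo-3-pentyl-1H-isochromen-8-yl]oxy}methyl)-6-pentyl-4H-pyran-4-one | CCCCCc1cc(=O)cc(COc2cc(OCc3ccccc3)cc3cc(CCCCC)oc(=O)c23)o1
A9 | alternative 3 | 1-{[6-(benzyloxy)-1-oxo-3-pentyl-1H-isochromen-8-yl]oxy}undecane-2,4,6-trione | CCCCCC(=O)CC(=O)CC(=O)COc1cc(OCc2ccccc2)cc2cc(CCCCC)oc(=O)c12
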